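An activator cannot both join a substrate and join another activator.

| flask | substrate | activator | time | remark |
|---|---|---|---|---|
| dusk | 0.50 mM (fed, over 8.00 min) | 0.450 mM | 10 min | a stirred flask in which substrate is dosed at a steady rate over 8.00 min without added volume, worked up at 10 min |
| dawn | 0.50 mM | 0.450 mM |  | one stirred flow tank at steady state, fed with the mixture as stated, mean residence time 10 min |
| autumn | 0.50 mM | 0.450 mM | 10 min | everything together in a closed stirred flask, run for 10 min |
| winter | 0.50 mM | 0.450 mM (fed, over 8.00 min) | 10 min | a stirred flask in which activator is dosed at a steady rate over 8.00 min without added volume, worked up at 10 min |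

- the set-up with the highest amount of ring at the outlet or at the end, in percent of the substrate put in ("none" if the first two lie within 2 percentage points) (dusk / dawn / autumn / winter / none)
- amount of ring at the outlet or at the end, in percent of the substrate put in, dusk
- amount of ring at the outlet or at the end, in percent of the substrate put in, dawn
- amount of ring at the outlet or at the end, in percent of the substrate put in, autumn
- amount of ring at the outlet or at the end, in percent of the substrate put in, winter

    substrate ⇌ dormant form (K1 = 0.52, k1 = 0.011 s⁻¹)
    substrate + activated form → open dimer (k2 = 6.4 L mol⁻¹ s⁻¹)
    substrate + activator → activated form (k3 = 41 L mol⁻¹ s⁻¹)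
    2 activator → homo dimer (k4 = 40 L mol⁻¹ s⁻¹)
    activated form → ring (k5 = 0.0080 s⁻¹)

Divide one use of activator by the other and time drops out: σ, a selectivity factor, is the constant of activation k3 times substrate, divided by 2 times the constant of dimerisation k4 times activator. Above one, activation takes more of the activator. In autumn, at mixing, σ is 0.569, which is below one. In dusk the first half-life of activator by dimerisation alone, 0.463 min, is far shorter than the dosing time of 8.00 min, so I put dusk last.

In winter, substrate and dormant form relax in 0.359 min, far shorter than the dosing. Free substrate therefore soon stands near S0 = cA/(1+K1), or 0.329 mM, with cA its charge. Take activator as steady, so that its feed equals its two uses together; setting σ to one at S0 then gives the crossover feed, F* = k3²S0²/k4, the activator feed at which the two uses are equal, 0.273 mM min⁻¹. The winter feed is 0.0563 mM min⁻¹, which is 0.206 of F*. So my order is winter, autumn, dusk; dawn I did not reckon.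

The forecast gives 12.5 % for dusk, 35 % for dawn, 37 % for autumn and 44 % for winter, and picks winter, holding that “ring yield depends on keeping [activator] low while substrate is plentiful”.

The simulation gives 12.0 %, 34.8 %, 37.0 % and 41.4 % in the same order, so winter is best. Winter leads autumn by 4.4 percentage points, and the forecast would be wrong if a run brought that lead within 2 points. In winter at 4.42 min, σ stands at 1.8, which is above one.

Now charge a neighbour of winter with 2.0 mM of substrate. S0 becomes 1.32 mM and F* becomes 4.37 mM min⁻¹, so the same feed is 0.0129 of it, and I expect a smaller share of activator in homo dimer than in winter. That flask ends with 0.00722 mM of homo dimer, holding 3.21 % of the activator charge against 33.4 % in winter. Its open dimer stands at 19.2 % and its ring at 11.2 %.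

The numbers of this flask belong to no real substance; the flask was simulated.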